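(The readings come from a simulation with made-up constants; scatter was added.)

The rate constants are hidden, but one ratio of them can be read from the runs. Partner decomposes in first order and meets substrate in second order, so at any moment the partner decomposed per substrate reacted is a nearly constant concentration A over c(substrate), both hands together, and it drifts upward as substrate thins.

| setting | summer | winter | midnight | flask |
|---|---|---|---|---|
| left-handed substrate | 0.0010 M | 0.0010 M | 0.0015 M | 0.0010 M |
| right-handed substrate | 0.0010 M | 0.0010 M | 0.0015 M | 0.0010 M |
| partner | 1.5 equiv | 6 equiv | 3 equiv | 3.00 equiv |
| remark | run made earlier | run made earlier | run made earlier |  |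
| time |  |  |  | 2.0 min |

- summer (time / s: left-handed substrate / %, right-handed substrate / %, left-handed product / %): 10.0: 42, 44, 8; 15.0: 40, 43, 7; 25.0: 43, 43, 10; 40.0: 39, 42, 12; 60.0: 37, 45, 10; 80.0: 39, 47, 8; 90.0: 37, 41, 6
- winter (time / s: left-handed substrate / %, right-handed substrate / %, left-handed product / %): 10.0: 22, 28, 29; 12.0: 23, 29, 29; 20.0: 22, 33, 31; 25.0: 20, 29, 33; 40.0: 15, 27, 30; 60.0: 18, 30, 27; 90.0: 19, 26, 29
- midnight (time / s: left-handed substrate / %, right-handed substrate / %, left-handed product / %): 10.0: 28, 35, 20; 25.0: 27, 37, 22; 40.0: 25, 34, 22; 60.0: 27, 39, 21; 90.0: 30, 33, 22

(standard deviation of a reading: 2 percentage points)

- partner is single-handed; left-handed substrate and right-handed substrate are mirror images of each other, charged as a racemate, each of them at the stated concentration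
- the numbers in the tables scatter by 2 percentage points (one standard deviation)
- steps under discussion: partner + left-handed substrate -> left-handed product; left-handed product <-> right-handed product; partner -> decomposed reagent; partner + right-handed substrate -> right-handed product; partner -> decomposition product
- an excess is below zero if the other one leads
- the handed part of partner does not stay in what it makes, so the products of the two hands are mirror images too

- part of the left-handed substrate and right-handed substrate charged together that has reacted at 2.0 min
- excess of left-handed product over right-handed product in the product at 2.0 min
- excess of right-handed substrate over left-handed substrate among what is left of the two at 2.0 min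

The substrate readings barely move after the first one, so I read each plateau as the end of substrate consumption. The part reacted is 16.9 % in summer, 51.3 % in winter and 37.0 % at midnight. Taking c(substrate) half-way through the reaction, A comes out as 6.32 mM, 7.21 mM and 7.47 mM, so I keep the mean, 7.00 mM.

Solving the same balance for this flask gives 29.4 % reacted and W = 4.10, the waste ratio, meaning partner decomposed per substrate reacted over the run. W counts both hands together, so it tells how far the flask goes but gives neither excess.

The forecast says 29.7 % reacted (27 % to 33 %), an excess of left-handed product of 20.5 % (13 % to 25 %) and an excess of right-handed substrate of 9.2 % (7.5 % to 11 %), noting “Slow racemisation is possible”.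

The flask gives 30.9 % reacted, an excess of left-handed product of 4.57 % and an excess of right-handed substrate of 10.3 %.

    partner + left-handed substrate → left-handed product (k = 31.9 /M/s)
    left-handed product ⇌ right-handed product (k = 0.00699 /s)
    partner → decomposed reagent (k = 0.158 /s)
    partner + right-handed substrate → right-handed product (k = 18.1 /M/s)
    partner → decomposition product (k = 6.28 × 10⁻⁴ /s)

The flask's waste ratio is 3.85 against my 4.10, and for the neighbour with 5.10 equiv of partner, the same balance gives 4.54 where that flask shows 4.40. The forecast's excess of left-handed product stands 16 percentage points above the flask's, and the slowest mode of the flask as it stands at the asked time has a half-life of 0.826 min, shorter than the 2.0 min asked, while right-handed product climbs from 11.3 % at 0.200 min to 14.8 % at 2.00 min.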